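## The problem

The target **23** is a dibenzo[b,f]oxepine (rings A, B, C) whose C10=C11 double bond is also the enol ether double bond of a 3,4-dihydro-2H-pyran (ring D: O1'–C2'–C3'–C4'–C11=C10). C10 carries ring C and the ring D oxygen; C11 carries ring A and the ring D methylene group. Ring D holds the only two stereocentres: the quaternary carbon C2' (S; methyl, homoprenyl, ring oxygen) and the adjacent carbinol carbon C3' (S), with the hydroxyl trans to the methyl group. Being adjacent, they can be related by one stereospecific operation, but nothing else in the molecule can induce them and they control nothing further, so their absolute configuration must come from a reagent. The sensitive groups are the tetrasubstituted, doubly aryl-conjugated enol ether (acid), two trisubstituted olefins (one a prenyl group ortho to a phenol, which cyclises to a chroman under acid) and electron-rich phenols. Strong acid, hydrogenation and electrophilic oxidants are therefore excluded late in the route. Ring A is 1,2,4,5-tetrasubstituted (C11, ether oxygen, hydroxyl para to C11, prenyl ortho to that hydroxyl) and needs a regiodefined arene early. Ring C carries only three substituents: the ether oxygen, C10 on the neighbouring carbon, and one hydroxyl para to C10. Its six carbons can therefore come from three alkynes, and because the bond between its oxygen-bearing and C10-bearing carbons is also a ring B bond, joining an ethynyl ether on the ring A oxygen to an alkyne on C10 closes the oxepine in the same event.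

## Retrosynthesis

**23 ⇐ 22 ⇐ 21 ⇐ 20.** The last three operations change no C–C bond: O–Si cleavage (**22**), C–Si to C–H exchange (**21**) and C–B to C–O exchange (**20**). Boron marks the future ring C hydroxyl and silicon is the group that steers the ring-forming step. Both must be removable without acid, which fluoride, silanolate and perborate allow. **20** is not simpler in skeleton, but it is the direct product of the ring-forming step.

**20 ⇐ 18 + 19.** Three C–C bonds of ring C are cut, one of which is also the ring B bond between the oxygen-bearing carbon of ring C and the carbon attached to C10. The neighbouring cuts (the diaryl ether C–O bond or the C10–aryl bond) would need a prefabricated trisubstituted ring C and a late, selective unmasking of one phenol. The cyclotrimerisation instead assembles ring C from two-carbon pieces and closes ring B in the same step. Diyne **18** contains only rings A and D. The forward reaction must close a seven-membered ring and must orient boronate **19**; the silyl group on the C10 alkyne is there for the second task.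

**18 ⇐ 17 ⇐ 15 + 16 ⇐ 14.** Both alkynes are installed late. The ethynyl ether is too labile to carry, so it is released from a dichlorovinyl ether in the last step before cyclisation. The C10–alkyne bond is cut back to ketene acetal phosphate **15** and alkyne **16**, and **15** to lactone **14**, whose carbonyl carbon is C10 and whose α-carbon is C11. Cross-coupling is preferred to acetylide addition and dehydration because the α-aryl lactone enolises easily. **14** is a monocyclic δ-lactone. The dichlorovinyl ether must survive enolate formation and palladium catalysis.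

**14 ⇐ 12 ⇐ 11 + 3.** The lactone C–O bond at the quaternary carbon and the Cα–CH2 bond are cut. The C–O bond is made by opening a cis-epoxide at its tertiary carbon with the ester carbonyl oxygen (inversion), which turns the epoxide into the trans hydroxyl/methyl pair of ring D. Lactonising a free diol would give the γ-lactone through the nearer secondary hydroxyl, and dihydroxylating a neryl arylacetate could not distinguish three trisubstituted olefins. A tert-butyl ester is needed so that the alkyl group can leave as a cation. **12** is acyclic and comes from enolate alkylation of **11** with triflate **3**.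

**3 ⇐ 2 ⇐ 1.** The epoxide is cut back to nerol. Asymmetric epoxidation touches only the allylic olefin and sets both ring D stereocentres in one reagent-controlled step. The Z geometry is essential: geraniol would give the hydroxyl cis to the methyl group.

**11 ⇐ 9 + 10; 9 ⇐ 7 + 8; 7 ⇐ 6 ⇐ 5 ⇐ 4.** Ring A comes from 2,4-dihydroxyphenylacetic acid **4**, whose carboxyl carbon becomes C10 and whose methylene carbon becomes C11. The aryl–prenyl bond is cut to iodide **7** and stannane **8**. The iodide is placed para to the free 2-hydroxyl after the 4-hydroxyl has been silylated selectively. The 2-hydroxyl then adds to dichloroacetylene from **10**; these two carbons become two ring C carbons, and the other four come from **16** and **19**. Differentiating the phenols by sterics is preferred to a lactone-based differentiation because the tert-butyl ester must be in place.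

## Roads not taken

**Alternative 1:** The cut goes through ring A, three of whose C–C bonds are made by a Danheiser benzannulation. Irradiation of diazo ketone A2 (Wolff rearrangement to a vinylketene) with aryl ethynyl ether A3 would give phenol A1 by (2+2) addition, four-electron ring opening and six-electron closure. A1 has the ether oxygen, hydroxyl, prenyl and the CH2CO2Me arm in place.
- Merits: the substitution pattern of ring A, prenyl included, is fixed by the connectivity of A2, so no arene halogenation or tin chemistry is needed. The diaryl ether exists from the start. Ynol ethers are proven partners in this benzannulation, so its key step is better precedented than the one chosen here.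
- Weak points: A1 still lacks ring B and ring D. The C10–ring C bond would need a later electrophilic closure onto ring C, which offers two positions ortho to the ether oxygen. The classical acylative closure leaves ring D to be annulated onto a ketone. A2 combines a diazo group, a skipped diene and an enolisable ester, so carbene addition to the olefin and olefin migration compete with the Wolff step.
- Comparison: it is the better way to make ring A but postpones the oxepine. The chosen plan spends five conventional steps (including a Stille coupling) on ring A and in return closes ring B and builds ring C in one operation.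

**Alternative 2:** The cut is the C11–ring A bond, made by ring expansion. n-BuLi would convert xanthenol A5 into a β-oxido carbenoid whose 1,2-aryl shift enlarges the central ring to oxepinone A4, with the complete ring D side chain on C11.
- Merits: the tricyclic core of A5 is symmetrical in its oxygenation, so either aryl group may migrate. Carbenoid ring expansions of ketone adducts are closer to precedent than a seven-membered cyclotrimerisation. Ring D would then close by dehydrative ketalisation onto the C10 ketone, which has no regiochemical ambiguity and is arguably safer than the epoxide opening in step 9.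
- Weak points: the prenyl group is missing. After the rearrangement, rings A and C differ only in their relation to the carbonyl group, so one prenyl group would have to go ortho to one of two nearly equivalent silyloxy groups. Desymmetrising the core earlier removes the symmetry that made the migration unambiguous. The gem-dibromide with two oxygenated stereocentres needs its own multistep synthesis.
- Comparison: better precedent for ring B and a safer ring D closure, but no regiocontrol on ring A, which the chosen plan settles in steps 4 to 6. Against this the chosen plan has to set an untested catalytic step.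

**Alternative 3:** The cut removes the O–C10 and C11–ring A bonds together. Pd(PPh3)4 with K2CO3 would couple aryl iodide A7 with hydroxy alkyne A8: the alkyne bound to arylpalladium iodide is attacked at C10 by the tertiary hydroxyl, and reductive elimination gives cis-diaryl dihydropyran A6. Ring B would follow by intramolecular etherification between the ring A oxygen and the ring C bromide.
- Merits: three fragments of similar size, every reaction of a known type, and no lactone, phosphate or ynol ether. The tertiary alcohol is made in an open chain, where epoxide opening cannot divert into a γ-lactone. This is probably the lowest-risk road to ring B.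
- Weak points: hydroxyl groups four atoms from an alkyne usually close 5-exo to alkylidene tetrahydrofurans, and the 6-endo attack needed here relies only on polarisation by the aryl group. The iodide must react in the presence of the bromide. A6 carries three aryl silyl ethers, exactly one of which must be removed before ring closure, which in practice means an orthogonal protecting group and extra steps.
- Comparison: similar length and better precedent. The chosen plan makes ring C and ring B together from two-carbon units, places the ring C oxygen in the same step and never has to single out one phenol late. The etherification endgame of this alternative is kept as the fallback for step 13.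

Key step: step 13

Remark: the carbon α to the carbonyl group in **12**, **13** and **14** forms without control and is carried as a mixture of epimers, because it becomes the sp2 carbon C11 in step 10.

Abbreviations in names: prenyl = 3-methylbut-2-en-1-yl; homoprenyl = 4-methylpent-3-en-1-yl; TIPSO = triisopropylsilyloxy; TBSO = tert-butyldimethylsilyloxy; TMS = trimethylsilyl; DCVO = (E)-1,2-dichloroethenyloxy; Bpin = 4,4,5,5-tetramethyl-1,3,2-dioxaborolan-2-yl; ArA = 2-(DCVO)-5-prenyl-4-(TIPSO)phenyl.

## Route

Step 1
Reactants: 1 nerol, (2Z)-3,7-dimethylocta-2,6-dien-1-ol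
Product: 2 (2S,3R)-2,3-epoxynerol, [(2S,3R)-3-methyl-3-homoprenyloxiran-2-yl]methanol
Conditions: Ti(OiPr)4 (10 mol%), diethyl L-(+)-tartrate (12 mol%), t-BuOOH, 4 Å molecular sieves, CH2Cl2, −20 °C
Reagents that add atoms: tert-butyl hydroperoxide CC(C)(C)OO
Why: Sharpless asymmetric epoxidation; only the allylic olefin is bound to titanium and epoxidised, and the L-(+)-tartrate complex delivers oxygen to the face that gives the (2S,3R)-epoxide. The Z geometry fixes CH2OH and homoprenyl cis on the oxirane, which step 9 converts into the trans hydroxyl/methyl arrangement of ring D.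

Step 2
Reactants: 2 (2S,3R)-2,3-epoxynerol
Product: 3 [(2S,3R)-3-methyl-3-homoprenyloxiran-2-yl]methyl trifluoromethanesulfonate
Conditions: Tf2O, 2,6-lutidine, CH2Cl2, −78 °C; used crude
Reagents that add atoms: trifluoromethanesulfonic anhydride O=S(=O)(OS(=O)(=O)C(F)(F)F)C(F)(F)F
Why: O-sulfonylation of a primary alcohol with a hindered base at low temperature; epoxy triflates can be used without purification and are reactive enough to alkylate an ester enolate at −78 °C, where the epoxide is not attacked.

Step 3
Reactants: 4 2,4-dihydroxyphenylacetic acid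
Product: 5 tert-butyl 2-(2,4-dihydroxyphenyl)acetate
Conditions: tert-butyl 2,2,2-trichloroacetimidate (2 equiv), THF–cyclohexane, 25 °C
Reagents that add atoms: tert-butyl 2,2,2-trichloroacetimidate CC(C)(C)OC(=N)C(Cl)(Cl)Cl
Why: Imidate esterification without added acid; the carboxylic acid protonates the imidate and captures the tert-butyl cation, whereas phenols need a Lewis acid and stay free. The tert-butyl ester is required because step 9 needs an ester that loses its alkyl group as a cation.

Step 4
Reactants: 5 tert-butyl 2-(2,4-dihydroxyphenyl)acetate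
Product: 6 tert-butyl 2-[2-hydroxy-4-(TIPSO)phenyl]acetate
Conditions: TIPSCl (1.05 equiv), imidazole, CH2Cl2, 0 °C
Reagents that add atoms: triisopropylsilyl chloride CC(C)[Si](Cl)(C(C)C)C(C)C
Why: Regioselective phenol silylation; the bulky chlorosilane should react at the unhindered 4-hydroxyl, since the 2-hydroxyl is flanked by the CH2CO2t-Bu group and hydrogen-bonded to its carbonyl. Triisopropylsilyl is chosen over TBS because this aryl silyl ether must survive carbonate in DMF in step 7.

Step 5
Reactants: 6 tert-butyl 2-[2-hydroxy-4-(TIPSO)phenyl]acetate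
Product: 7 tert-butyl 2-[2-hydroxy-5-iodo-4-(TIPSO)phenyl]acetate
Conditions: N-iodosuccinimide, MeCN, 0 °C
Reagents that add atoms: N-iodosuccinimide O=C1CCC(=O)N1I
Why: Electrophilic aromatic iodination of a phenol; the free 2-hydroxyl directs para to C5, which is also ortho to the silyloxy group, while C3 between the two oxygens is shielded by the triisopropylsilyl group.

Step 6
Reactants: 7 tert-butyl 2-[2-hydroxy-5-iodo-4-(TIPSO)phenyl]acetate, 8 tributyl(prenyl)stannane
Product: 9 tert-butyl 2-[2-hydroxy-5-prenyl-4-(TIPSO)phenyl]acetate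
Conditions: 8 (1.5 equiv), Pd(PPh3)4 (5 mol%), DMF, 90 °C
Reagents that add atoms: none
Why: Stille coupling of an aryl iodide with an allylic stannane; reductive elimination from the prenylpalladium intermediate occurs at the unsubstituted terminus, so the linear prenyl group is expected. The free phenol and the ester are tolerated.

Step 7
Reactants: 9 tert-butyl 2-[2-hydroxy-5-prenyl-4-(TIPSO)phenyl]acetate, 10 trichloroethylene
Product: 11 tert-butyl 2-[2-(DCVO)-5-prenyl-4-(TIPSO)phenyl]acetate (tert-butyl 2-ArA-acetate)
Conditions: 10 (1.5 equiv), K2CO3, DMF, 60 °C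
Reagents that add atoms: none
Why: Dichlorovinyl ether synthesis; the phenoxide adds anti to dichloroacetylene generated in situ from trichloroethylene, giving the (E)-1,2-dichlorovinyl ether. This group is a robust masked ethynyl ether and also protects the phenol through steps 8 to 11.

Step 8
Reactants: 11 tert-butyl 2-ArA-acetate, 3 [(2S,3R)-3-methyl-3-homoprenyloxiran-2-yl]methyl trifluoromethanesulfonate
Product: 12 tert-butyl (2RS)-2-ArA-3-[(2S,3R)-3-methyl-3-homoprenyloxiran-2-yl]propanoate
Conditions: LiN(SiMe3)2 (1.05 equiv), THF, −78 °C; then 3, −78 to −40 °C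
Reagents that add atoms: none
Why: C-alkylation of a lithium ester enolate with a primary triflate; the silylamide is consumed by the far more acidic arylacetate proton before it can attack the dichlorovinyl ether, and the epoxide is inert at this temperature. The new α-centre forms as an epimer mixture and is planarised in step 10.

Step 9
Reactants: 12 tert-butyl (2RS)-2-ArA-3-[(2S,3R)-3-methyl-3-homoprenyloxiran-2-yl]propanoate
Product: 14 (3RS,5S,6S)-3-ArA-5-(TBSO)-6-methyl-6-homoprenyloxan-2-one, via hydroxy lactone 13 (not isolated)
Conditions: BF3·OEt2 (0.3 equiv), CH2Cl2, −78 °C; then 2,6-lutidine, TBSOTf, −78 to 0 °C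
Reagents that add atoms: tert-butyldimethylsilyl trifluoromethanesulfonate CC(C)(C)[Si](C)(C)OS(=O)(=O)C(F)(F)F
Why: Lewis-acid-promoted epoxy ester lactonisation; activation of the trisubstituted epoxide puts positive charge on the tertiary carbon, the ester carbonyl oxygen attacks there with inversion (6-endo), and loss of the tert-butyl cation as isobutene makes the δ-lactone irreversible. C6 is set by inversion and C5 keeps the configuration from step 1, giving hydroxyl trans to methyl. The secondary alcohol is silylated in the same flask so that it cannot migrate the acyl group to form the γ-lactone.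

Step 10
Reactants: 14 (3RS,5S,6S)-3-ArA-5-(TBSO)-6-methyl-6-homoprenyloxan-2-one
Product: 15 (2S,3S)-5-ArA-3-(TBSO)-2-methyl-2-homoprenyl-3,4-dihydro-2H-pyran-6-yl diphenyl phosphate
Conditions: KN(SiMe3)2, (PhO)2P(O)Cl, THF–HMPA, −78 °C
Reagents that add atoms: diphenyl chlorophosphate O=P(Cl)(Oc1ccccc1)Oc1ccccc1
Why: O-phosphorylation of the potassium lactone enolate to a ketene acetal phosphate; the α-aryl proton is acidic, there is no β-leaving group (the silyloxy group is γ), and both stereocentres are untouched.

Step 11
Reactants: 15 (2S,3S)-5-ArA-3-(TBSO)-2-methyl-2-homoprenyl-3,4-dihydro-2H-pyran-6-yl diphenyl phosphate, 16 trimethylsilylacetylene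
Product: 17 (2S,3S)-5-ArA-3-(TBSO)-2-methyl-2-homoprenyl-6-[(trimethylsilyl)ethynyl]-3,4-dihydro-2H-pyran
Conditions: 16 (3 equiv), Pd(PPh3)4 (10 mol%), CuI (20 mol%), Et3N, DMF, 25 to 50 °C
Reagents that add atoms: none
Why: Sonogashira coupling of a lactone-derived ketene acetal phosphate with a terminal alkyne under zerovalent palladium and CuI; the enol phosphate is the only group that adds oxidatively here, since the vinylic chlorides of the dichlorovinyl ether need electron-rich ligands and heat.

Step 12
Reactants: 17 (2S,3S)-5-ArA-3-(TBSO)-2-methyl-2-homoprenyl-6-[(trimethylsilyl)ethynyl]-3,4-dihydro-2H-pyran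
Product: 18 (2S,3S)-5-[2-(ethynyloxy)-5-prenyl-4-(TIPSO)phenyl]-3-(TBSO)-2-methyl-2-homoprenyl-6-[(trimethylsilyl)ethynyl]-3,4-dihydro-2H-pyran
Conditions: n-BuLi (2.5 equiv), THF, −78 to −40 °C; then MeOH, −78 °C; used at once
Reagents that add atoms: none
Why: Conversion of a 1,2-dichlorovinyl ether into an ynol ether; n-BuLi eliminates HCl and exchanges the remaining chlorine for lithium, and the lithium alkynyl ether is protonated cold. Silyl ethers, the C-silyl alkyne and the enol ether are inert to n-BuLi at this temperature.

Step 13
Reactants: 18 diyne (as named in step 12), 19 2-ethynyl-4,4,5,5-tetramethyl-1,3,2-dioxaborolane (ethynyl-Bpin)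
Product: 20 tetracycle: 23 carrying TIPS on the ring A oxygen and TBS on the C3' oxygen, with Bpin on ring C in place of the hydroxyl (para to C10) and TMS on the ring C carbon ortho to C10
Conditions: [Rh(cod)2]BF4 (10 mol%), rac-BINAP (10 mol%), activated with H2 in CH2Cl2 and degassed; 19 (3 equiv); 18 added over 4 h, (CH2Cl)2, 25 to 40 °C
Reagents that add atoms: none
Why: Proposed new method: the cationic monovalent rhodium–BINAP fragment is expected to bind both alkynes of 18, cyclise them oxidatively to a rhodacyclopentadiene fused to the nascent oxepine, insert alkyne 19 and release the arene by reductive elimination; the closest known reaction type is the cationic rhodium-catalysed (2+2+2) cycloaddition of tethered 1,6- and 1,7-diynes with monoalkynes, which accepts aryl ethynyl ethers and alkynylboronates but has not been shown for a diaryl-ether-type tether closing a seven-membered ring. Ring C is closed as a six-membered carbocycle from three alkynes by formation of three C–C bonds. Ring B is closed in the oxidative cyclisation, by the bond between the oxygen-bearing carbon of the ynol ether and the alkyne carbon attached to C10 (seven-membered; the tether is one oxygen and four sp2 carbons). Ring A and the cis C10=C11 double bond hold the two alkynes on the same side, so the entropic cost of the medium ring should be small, and aromatisation of ring C supplies the driving force. No stereocentre is formed, and C2' and C3' are spectators. The selectivity that matters is the orientation of 19: the trimethylsilyl group on the C10 alkyne should force the unsubstituted carbon of 19 to bond to the silylated carbon, placing Bpin para to C10 and meta to the ether oxygen. Cross-trimerisation is favoured over homo-trimerisation by slow addition of 18 to excess 19, and the trisubstituted olefins do not compete with alkynes for the catalyst.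

Step 14
Reactants: 20 tetracyclic boronate
Product: 21 tetracyclic phenol: as 20 but with hydroxyl in place of Bpin (TMS on ring C, TIPS on the ring A oxygen and TBS on the C3' oxygen retained)
Conditions: NaBO3·4H2O (3 equiv), THF–H2O (1:1), 25 °C
Reagents that add atoms: sodium perborate [Na+].[O-]B1OO1
Why: Oxidation of an arylboronic ester to a phenol with perborate; the reagent is mild enough to leave the trisubstituted olefins, the enol ether, the silyl ethers and the aryl C–Si bond intact.

Step 15
Reactants: 21 tetracyclic phenol
Product: 22 the C3' O-TBS ether of 23 (ring C without silicon, both phenols free)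
Conditions: KOSiMe3 (4 equiv), DMSO–H2O (20:1), 70 °C
Reagents that add atoms: none
Why: Base-mediated protodesilylation of an aryltrimethylsilane by silanolate in wet DMSO (pentacoordinate silicate, protonation of the departing aryl group); the C–Si bond is ortho to the bulky C10 substituent, which should accelerate cleavage, and the basic medium spares the enol ether and prenyl groups. The aryl silyl ether is expected to cleave under the same conditions and the hindered secondary silyl ether to persist.

Step 16
Reactants: 22 the C3' O-TBS ether of 23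
Product: 23 target CNP0185870.1: dibenzo[b,f]oxepine with ring D [(2'S,3'S)-3'-hydroxy-2'-methyl-2'-homoprenyl-3',4'-dihydro-2'H-pyran] fused across C10=C11 (ring oxygen on C10), hydroxyl on ring A para to C11 with prenyl ortho to it, hydroxyl on ring C para to C10
Conditions: Bu4NF (3 equiv), THF, 0 to 25 °C
Reagents that add atoms: none
Why: Fluoride-mediated cleavage of the remaining silyl ether (and of any aryl silyl ether that survived step 15) under non-acidic conditions; no stereocentre is touched.

## Compound list

1 | nerol, (2Z)-3,7-dimethylocta-2,6-dien-1-ol | CC(C)=CCC/C(C)=C\CO | starting material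
2 | [(2S,3R)-3-methyl-3-homoprenyloxiran-2-yl]methanol | OC[C@@H]1O[C@]1(C)CCC=C(C)C | intermediate
3 | [(2S,3R)-3-methyl-3-homoprenyloxiran-2-yl]methyl trifluoromethanesulfonate | FC(F)(F)S(=O)(=O)OC[C@@H]1O[C@]1(C)CCC=C(C)C | intermediate
4 | 2,4-dihydroxyphenylacetic acid | OC(=O)Cc1ccc(O)cc1O | starting material
5 | tert-butyl 2-(2,4-dihydroxyphenyl)acetate | CC(C)(C)OC(=O)Cc1ccc(O)cc1O | intermediate
6 | tert-butyl 2-[2-hydroxy-4-(TIPSO)phenyl]acetate | CC(C)(C)OC(=O)Cc1ccc(O[Si](C(C)C)(C(C)C)C(C)C)cc1O | intermediate
7 | tert-butyl 2-[2-hydroxy-5-iodo-4-(TIPSO)phenyl]acetate | CC(C)(C)OC(=O)Cc1cc(I)c(O[Si](C(C)C)(C(C)C)C(C)C)cc1O | intermediate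
8 | tributyl(3-methylbut-2-en-1-yl)stannane | CCCC[Sn](CCCC)(CCCC)CC=C(C)C | starting material
9 | tert-butyl 2-[2-hydroxy-5-prenyl-4-(TIPSO)phenyl]acetate | CC(C)(C)OC(=O)Cc1cc(CC=C(C)C)c(O[Si](C(C)C)(C(C)C)C(C)C)cc1O | intermediate
10 | trichloroethylene | ClC=C(Cl)Cl | starting material
11 | tert-butyl 2-[2-(DCVO)-5-prenyl-4-(TIPSO)phenyl]acetate | CC(C)(C)OC(=O)Cc1cc(CC=C(C)C)c(O[Si](C(C)C)(C(C)C)C(C)C)cc1O/C(Cl)=C\Cl | intermediate
12 | tert-butyl (2RS)-2-ArA-3-[(2S,3R)-3-methyl-3-homoprenyloxiran-2-yl]propanoate | CC(C)(C)OC(=O)C(C[C@@H]1O[C@]1(C)CCC=C(C)C)c1cc(CC=C(C)C)c(O[Si](C(C)C)(C(C)C)C(C)C)cc1O/C(Cl)=C\Cl | intermediate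
13 | (3RS,5S,6S)-3-ArA-5-hydroxy-6-methyl-6-homoprenyloxan-2-one | CC(C)=CCC[C@]1(C)OC(=O)C(C[C@@H]1O)c1cc(CC=C(C)C)c(O[Si](C(C)C)(C(C)C)C(C)C)cc1O/C(Cl)=C\Cl | intermediate
14 | (3RS,5S,6S)-3-ArA-5-(TBSO)-6-methyl-6-homoprenyloxan-2-one | CC(C)=CCC[C@]1(C)OC(=O)C(C[C@@H]1O[Si](C)(C)C(C)(C)C)c1cc(CC=C(C)C)c(O[Si](C(C)C)(C(C)C)C(C)C)cc1O/C(Cl)=C\Cl | intermediate
15 | (2S,3S)-5-ArA-3-(TBSO)-2-methyl-2-homoprenyl-3,4-dihydro-2H-pyran-6-yl diphenyl phosphate | CC(C)=CCC[C@]1(C)OC(OP(=O)(Oc2ccccc2)Oc2ccccc2)=C(C[C@@H]1O[Si](C)(C)C(C)(C)C)c1cc(CC=C(C)C)c(O[Si](C(C)C)(C(C)C)C(C)C)cc1O/C(Cl)=C\Cl | intermediate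
16 | trimethylsilylacetylene | C#C[Si](C)(C)C | starting material
17 | (2S,3S)-5-ArA-3-(TBSO)-2-methyl-2-homoprenyl-6-[(trimethylsilyl)ethynyl]-3,4-dihydro-2H-pyran | CC(C)=CCC[C@]1(C)OC(C#C[Si](C)(C)C)=C(C[C@@H]1O[Si](C)(C)C(C)(C)C)c1cc(CC=C(C)C)c(O[Si](C(C)C)(C(C)C)C(C)C)cc1O/C(Cl)=C\Cl | intermediate
18 | (2S,3S)-5-[2-(ethynyloxy)-5-prenyl-4-(TIPSO)phenyl]-3-(TBSO)-2-methyl-2-homoprenyl-6-[(trimethylsilyl)ethynyl]-3,4-dihydro-2H-pyran | CC(C)=CCC[C@]1(C)OC(C#C[Si](C)(C)C)=C(C[C@@H]1O[Si](C)(C)C(C)(C)C)c1cc(CC=C(C)C)c(O[Si](C(C)C)(C(C)C)C(C)C)cc1OC#C | intermediate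
19 | 2-ethynyl-4,4,5,5-tetramethyl-1,3,2-dioxaborolane | C#CB1OC(C)(C)C(C)(C)O1 | starting material
20 | tetracycle: 23 with ring A O-TIPS, C3' O-TBS, Bpin on ring C para to C10 (in place of OH) and TMS on ring C ortho to C10 | CC(C)=CCC[C@]1(C)OC2=C(C[C@@H]1O[Si](C)(C)C(C)(C)C)c1cc(CC=C(C)C)c(O[Si](C(C)C)(C(C)C)C(C)C)cc1Oc1cc(B3OC(C)(C)C(C)(C)O3)cc([Si](C)(C)C)c12 | intermediate
21 | tetracycle: 23 with ring A O-TIPS, C3' O-TBS and TMS on ring C ortho to C10 | CC(C)=CCC[C@]1(C)OC2=C(C[C@@H]1O[Si](C)(C)C(C)(C)C)c1cc(CC=C(C)C)c(O[Si](C(C)C)(C(C)C)C(C)C)cc1Oc1cc(O)cc([Si](C)(C)C)c12 | intermediate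
22 | C3' O-TBS ether of 23 | CC(C)=CCC[C@]1(C)OC2=C(C[C@@H]1O[Si](C)(C)C(C)(C)C)c1cc(CC=C(C)C)c(O)cc1Oc1cc(O)ccc12 | intermediate
23 | CNP0185870.1, (2'S,3'S)-configured pyrano-fused dibenzo[b,f]oxepine as described in step 16 | CC(C)=CCC[C@]1(C)OC2=C(C[C@@H]1O)c1cc(CC=C(C)C)c(O)cc1Oc1cc(O)ccc12 | target

## Step count and risk

Total steps: 16. Longest linear sequence: 14 steps (steps 3 to 16, from **4**); the nerol branch (steps 1 and 2) joins at step 8.

**Step 13 (key step).** The oxidative cyclisation that has to close the seven-membered ring may be slower than homo-trimerisation of **19**, or than rhodium- or acid-induced hydration and oligomerisation of the ethynyl ether. Insertion of **19** in the reverse orientation is the second risk, because the silyl group is the only element that directs it.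
Fallback, with known reactions only, from **15** back to the route at **23**: ring C is introduced intact and ring B is closed through its C–O bond.
- Suzuki–Miyaura coupling of **15** with [2-chloro-4-(triisopropylsilyloxy)phenyl]boronic acid F1 should give the cis-diaryl dihydropyran F2. F1 is made from commercial 2-chloro-4-hydroxyphenylboronic acid with TIPSCl and imidazole. Coupling conditions are Pd(PPh3)4, aqueous Na2CO3, DME, 60 °C, under which neither kind of C–Cl bond should react.
- n-BuLi (THF, −78 to −40 °C) converts the dichlorovinyl ether into the ethynyl ether F3.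
- F3 is hydrated (pyridinium tosylate, wet THF, 0 °C) to the aryl acetate F4.
- Pyrrolidine (THF, 0 °C) removes the acetyl group to give the phenol F5.
- Palladium-catalysed intramolecular diaryl ether formation from the aryl chloride (Pd(OAc)2, t-BuXPhos, K3PO4, toluene, 100 °C) closes ring B to the tris-silyl ether F6.
- Bu4NF removes all three silyl groups and gives **23**.

**Step 9.** The ester carbonyl may attack the secondary epoxide carbon (5-exo), the activated epoxide may undergo hydride shift to a ketone (Meinwald rearrangement), or the acyl group of the δ-lactone may migrate to the secondary hydroxyl before silylation. The first and third lead to γ-lactones, the thermodynamic sink.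
Fallback, from **2** back to the route at **14**: the two oxygens are differentiated before the carboxyl group is present.
- Acid-catalysed hydrolysis of **2** (HClO4 cat., THF–H2O, 0 °C) opens the epoxide at the tertiary carbon with inversion and gives (2S,3S)-3,7-dimethyloct-6-ene-1,2,3-triol F7.
- Selective sulfonylation of the primary hydroxyl (TsCl, Et3N, Bu2SnO cat., CH2Cl2) gives the primary tosylate F8.
- Silylation of the secondary hydroxyl (TBSOTf, 2,6-lutidine, −78 °C) gives the 2-O-TBS tosylate F9, in which only the tertiary hydroxyl is free.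
- The lithium enolate of **11** (LiN(SiMe3)2, one extra equivalent for the hydroxyl, THF–DMPU, −78 to 0 °C) is alkylated with F9 to give the hydroxy ester F10.
- The tertiary alkoxide of F10 (NaH, THF, 0 to 25 °C) closes onto the tert-butyl ester to give **14**. Only the δ-lactone can form because the secondary oxygen is already silylated.

**Step 11.** Oxidative addition at the tetrasubstituted, α-aryl ketene acetal phosphate may be slow, so that hydrolysis back to the lactone or alkyne homocoupling takes over.
Fallback, from **14** back to the route at **17**: 1,2-addition and dehydration replace the cross-coupling.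
- The cerium acetylide from **16** (n-BuLi, then CeCl3, THF, −78 °C) adds to carbonyl groups with little enolisation and should convert **14** into the lactol 3-ArA-5-(TBSO)-6-methyl-6-homoprenyl-2-[(trimethylsilyl)ethynyl]oxan-2-ol F11.
- Dehydration through the alkynyl-stabilised oxocarbenium ion ((CF3CO)2O, 2,6-lutidine, CH2Cl2, −20 °C) removes the benzylic proton and gives **17**.

**Step 15.** Cleavage of the aryl C–Si bond may be slow because ring C is electron-rich and present as a phenoxide, so that prolonged heating in base leads to oxidative or base-induced decomposition.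
Fallback, from **17** back to the route at **23**: the silyl placeholder is given up before ring C is made.
- K2CO3 in MeOH (0 °C) removes the alkynyl silyl group of **17** to give the terminal enyne F12.
- n-BuLi (3.5 equiv), as in step 12, gives the doubly terminal diyne F13.
- Cyclotrimerisation with **19**, as in step 13, gives the boronate F14. There is now no steric control over the orientation of **19**, so the regioisomeric boronate must be suppressed by ligand choice or removed by chromatography.
- NaBO3·4H2O gives the phenol F15, and Bu4NF gives **23**.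

## Further compounds

F1 | step 13 | [2-chloro-4-(triisopropylsilyloxy)phenyl]boronic acid | OB(O)c1ccc(O[Si](C(C)C)(C(C)C)C(C)C)cc1Cl
F2 | step 13 | (2S,3S)-5-ArA-6-[2-chloro-4-(TIPSO)phenyl]-3-(TBSO)-2-methyl-2-homoprenyl-3,4-dihydro-2H-pyran | CC(C)=CCC[C@]1(C)OC(c2ccc(O[Si](C(C)C)(C(C)C)C(C)C)cc2Cl)=C(C[C@@H]1O[Si](C)(C)C(C)(C)C)c1cc(CC=C(C)C)c(O[Si](C(C)C)(C(C)C)C(C)C)cc1O/C(Cl)=C\Cl
F3 | step 13 | (2S,3S)-6-[2-chloro-4-(TIPSO)phenyl]-5-[2-(ethynyloxy)-5-prenyl-4-(TIPSO)phenyl]-3-(TBSO)-2-methyl-2-homoprenyl-3,4-dihydro-2H-pyran | CC(C)=CCC[C@]1(C)OC(c2ccc(O[Si](C(C)C)(C(C)C)C(C)C)cc2Cl)=C(C[C@@H]1O[Si](C)(C)C(C)(C)C)c1cc(CC=C(C)C)c(O[Si](C(C)C)(C(C)C)C(C)C)cc1OC#C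
F4 | step 13 | 2-[(2S,3S)-6-[2-chloro-4-(TIPSO)phenyl]-3-(TBSO)-2-methyl-2-homoprenyl-3,4-dihydro-2H-pyran-5-yl]-4-prenyl-5-(TIPSO)phenyl acetate | CC(C)=CCC[C@]1(C)OC(c2ccc(O[Si](C(C)C)(C(C)C)C(C)C)cc2Cl)=C(C[C@@H]1O[Si](C)(C)C(C)(C)C)c1cc(CC=C(C)C)c(O[Si](C(C)C)(C(C)C)C(C)C)cc1OC(C)=O
F5 | step 13 | 2-[(2S,3S)-6-[2-chloro-4-(TIPSO)phenyl]-3-(TBSO)-2-methyl-2-homoprenyl-3,4-dihydro-2H-pyran-5-yl]-4-prenyl-5-(TIPSO)phenol | CC(C)=CCC[C@]1(C)OC(c2ccc(O[Si](C(C)C)(C(C)C)C(C)C)cc2Cl)=C(C[C@@H]1O[Si](C)(C)C(C)(C)C)c1cc(CC=C(C)C)c(O[Si](C(C)C)(C(C)C)C(C)C)cc1O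
F6 | step 13 | 23 as its ring A O-TIPS, ring C O-TIPS and C3' O-TBS tris-silyl ether | CC(C)=CCC[C@]1(C)OC2=C(C[C@@H]1O[Si](C)(C)C(C)(C)C)c1cc(CC=C(C)C)c(O[Si](C(C)C)(C(C)C)C(C)C)cc1Oc1cc(O[Si](C(C)C)(C(C)C)C(C)C)ccc12
F7 | step 9 | (2S,3S)-3,7-dimethyloct-6-ene-1,2,3-triol | CC(C)=CCC[C@](C)(O)[C@@H](O)CO
F8 | step 9 | (2S,3S)-2,3-dihydroxy-3,7-dimethyloct-6-en-1-yl 4-methylbenzenesulfonate | CC(C)=CCC[C@](C)(O)[C@@H](O)COS(=O)(=O)c1ccc(C)cc1
F9 | step 9 | (2S,3S)-2-(TBSO)-3-hydroxy-3,7-dimethyloct-6-en-1-yl 4-methylbenzenesulfonate | CC(C)=CCC[C@](C)(O)[C@@H](O[Si](C)(C)C(C)(C)C)COS(=O)(=O)c1ccc(C)cc1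
F10 | step 9 | tert-butyl (2RS,4S,5S)-2-ArA-4-(TBSO)-5-hydroxy-5,9-dimethyldec-8-enoate | CC(C)=CCC[C@](C)(O)[C@@H](O[Si](C)(C)C(C)(C)C)CC(C(=O)OC(C)(C)C)c1cc(CC=C(C)C)c(O[Si](C(C)C)(C(C)C)C(C)C)cc1O/C(Cl)=C\Cl
F11 | step 11 | (2RS,3RS,5S,6S)-3-ArA-5-(TBSO)-6-methyl-6-homoprenyl-2-[(trimethylsilyl)ethynyl]oxan-2-ol | CC(C)=CCC[C@]1(C)OC(O)(C#C[Si](C)(C)C)C(C[C@@H]1O[Si](C)(C)C(C)(C)C)c1cc(CC=C(C)C)c(O[Si](C(C)C)(C(C)C)C(C)C)cc1O/C(Cl)=C\Cl
F12 | step 15 | (2S,3S)-5-ArA-6-ethynyl-3-(TBSO)-2-methyl-2-homoprenyl-3,4-dihydro-2H-pyran | CC(C)=CCC[C@]1(C)OC(C#C)=C(C[C@@H]1O[Si](C)(C)C(C)(C)C)c1cc(CC=C(C)C)c(O[Si](C(C)C)(C(C)C)C(C)C)cc1O/C(Cl)=C\Cl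
F13 | step 15 | (2S,3S)-6-ethynyl-5-[2-(ethynyloxy)-5-prenyl-4-(TIPSO)phenyl]-3-(TBSO)-2-methyl-2-homoprenyl-3,4-dihydro-2H-pyran | CC(C)=CCC[C@]1(C)OC(C#C)=C(C[C@@H]1O[Si](C)(C)C(C)(C)C)c1cc(CC=C(C)C)c(O[Si](C(C)C)(C(C)C)C(C)C)cc1OC#C
F14 | step 15 | 23 with ring A O-TIPS, C3' O-TBS and Bpin on ring C in place of the hydroxyl | CC(C)=CCC[C@]1(C)OC2=C(C[C@@H]1O[Si](C)(C)C(C)(C)C)c1cc(CC=C(C)C)c(O[Si](C(C)C)(C(C)C)C(C)C)cc1Oc1cc(B3OC(C)(C)C(C)(C)O3)ccc12
F15 | step 15 | 23 as its ring A O-TIPS and C3' O-TBS bis-silyl ether | CC(C)=CCC[C@]1(C)OC2=C(C[C@@H]1O[Si](C)(C)C(C)(C)C)c1cc(CC=C(C)C)c(O[Si](C(C)C)(C(C)C)C(C)C)cc1Oc1cc(O)ccc12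
A1 | alternative 1 | methyl 2-[4-hydroxy-5-prenyl-2-[3-(triisopropylsilyloxy)phenoxy]phenyl]acetate | COC(=O)Cc1cc(CC=C(C)C)c(O)cc1Oc1cccc(O[Si](C(C)C)(C(C)C)C(C)C)c1
A2 | alternative 1 | methyl (5E)-3-diazo-9-methyl-4-oxodeca-5,8-dienoate | COC(=O)CC(=[N+]=[N-])C(=O)/C=C/CC=C(C)C
A3 | alternative 1 | 1-(ethynyloxy)-3-(triisopropylsilyloxy)benzene | C#COc1cccc(O[Si](C(C)C)(C(C)C)C(C)C)c1
A4 | alternative 2 | 11-[(2S,3S)-2-(TBSO)-3,7-dimethyl-3-(triethylsilyloxy)oct-6-enyl]dibenzo[b,f]oxepin-10(11H)-one bearing TBSO para to C10 on ring C and para to C11 on ring A | CC(C)=CCC[C@](C)(O[Si](CC)(CC)CC)[C@@H](O[Si](C)(C)C(C)(C)C)CC1C(=O)c2ccc(O[Si](C)(C)C(C)(C)C)cc2Oc2cc(O[Si](C)(C)C(C)(C)C)ccc12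
A5 | alternative 2 | 9-[(3S,4S)-1,1-dibromo-3-(TBSO)-4,8-dimethyl-4-(triethylsilyloxy)non-7-enyl]-3,6-bis(TBSO)xanthen-9-ol | CC(C)=CCC[C@](C)(O[Si](CC)(CC)CC)[C@@H](O[Si](C)(C)C(C)(C)C)CC(Br)(Br)C1(O)c2ccc(O[Si](C)(C)C(C)(C)C)cc2Oc2cc(O[Si](C)(C)C(C)(C)C)ccc12
A6 | alternative 3 | (2S,3S)-6-[2-bromo-4-(TBSO)phenyl]-5-[2,4-bis(TBSO)-5-prenylphenyl]-3-(TBSO)-2-methyl-2-homoprenyl-3,4-dihydro-2H-pyran | CC(C)=CCC[C@]1(C)OC(c2ccc(O[Si](C)(C)C(C)(C)C)cc2Br)=C(C[C@@H]1O[Si](C)(C)C(C)(C)C)c1cc(CC=C(C)C)c(O[Si](C)(C)C(C)(C)C)cc1O[Si](C)(C)C(C)(C)C
A7 | alternative 3 | 1-iodo-2,4-bis(TBSO)-5-prenylbenzene | CC(C)=CCc1cc(I)c(O[Si](C)(C)C(C)(C)C)cc1O[Si](C)(C)C(C)(C)C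
A8 | alternative 3 | (4S,5S)-1-[2-bromo-4-(TBSO)phenyl]-4-(TBSO)-5,9-dimethyldec-8-en-1-yn-5-ol | CC(C)=CCC[C@](C)(O)[C@@H](O[Si](C)(C)C(C)(C)C)CC#Cc1ccc(O[Si](C)(C)C(C)(C)C)cc1Br
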